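**Plan**

1. Target 17 is a hexasubstituted benzene ring fused to a 2,2-dimethyl-2H-pyran (chromene numbering: O1, C2–C4, C4a, C5–C8, C8a).
2. Enabling feature: on the benzene ring the arylethyl carbon C5 and the ester carbon C6 are neighbours and C6 is ortho to the C7 oxygen. A C5–C6 aryne polarised by the C7 alkoxy group can therefore take the carbon nucleophile at C5 and the acylating agent at C6 in one operation.
3. Retrosynthesis: the two phenol MOM groups are cut first, then C5–CH2 and C6–CO2Me together (aryne 1,2-difunctionalisation of a 5-chlorochromene), then the C7 O–MOM bond, then the pyran ring (C4–C4a and O1–C2), and last the C8–prenyl bond.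
4. Forward: 5-chlororesorcinol is C-prenylated between its hydroxyls, the pyran ring is closed with prenal (the only ring formed; both benzene rings are bought), the free phenol is protected, the aryne three-component coupling installs both remaining carbon substituents, and acid frees the two phenols.
5. Stereochemistry: there is none to set; the target has no stereocentre, the prenyl alkene carries two identical methyl groups and the pyran alkene is held cis by the ring.

Key step: step 6

Assumption: 5-chlorobenzene-1,3-diol and 4-(2-bromoethyl)phenol are taken as catalogue compounds; chlorine serves as the C5 leaving group because n-BuLi does not exchange it, so plain ortho-lithiation can start the aryne sequence.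

**Route**

Step 1
Reactants: 1 5-chlorobenzene-1,3-diol; 2 3-methylbut-2-en-1-ol
Product: 3 5-chloro-2-(3-methylbut-2-en-1-yl)benzene-1,3-diol
Conditions: acidic Al2O3, ClCH2CH2Cl, reflux (1 in slight excess)
Reagents that add atoms: none
Why: Alumina-promoted Friedel–Crafts ortho-allylation of a phenol with an allylic alcohol, in which the acidic surface binds both hydroxyls and ionises the alcohol beside them, so the unrearranged prenyl group should go to C2, the carbon ortho to both oxygens, as it does with 5-alkylresorcinols.

Step 2
Reactants: 3 5-chloro-2-(3-methylbut-2-en-1-yl)benzene-1,3-diol; 4 3-methylbut-2-enal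
Product: 6 5-chloro-2,2-dimethyl-8-(3-methylbut-2-en-1-yl)-2H-chromen-7-ol, via o-quinone methide 5 (not isolated)
Conditions: ethylenediammonium diacetate (20 mol %), xylene, reflux (4, 1.1 equiv)
Reagents that add atoms: none
Why: Ammonium salt-catalysed formal [3+3] chromene annulation (Knoevenagel-type condensation at a ring carbon ortho to one hydroxyl and para to the other, then oxa-6π electrocyclisation of the o-quinone methide), in which the two open ring positions of 3 are equivalent by symmetry so only one chromene can form, and near-stoichiometric aldehyde holds back a second annulation.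

Step 3
Reactants: 6 5-chloro-2,2-dimethyl-8-(3-methylbut-2-en-1-yl)-2H-chromen-7-ol
Product: 7 5-chloro-7-(methoxymethoxy)-2,2-dimethyl-8-(3-methylbut-2-en-1-yl)-2H-chromene
Conditions: MOMCl, i-Pr2NEt, CH2Cl2, 0 °C → rt
Reagents that add atoms: chloromethyl methyl ether (MOMCl), COCCl
Why: O-Alkylation of the phenol with an α-chloro ether under amine base (MOM ether formation), giving an acetal that is stable to organolithium and Grignard reagents and later acts as the ortho-directing and aryne-polarising group.

Step 4
Reactants: 8 4-(2-bromoethyl)phenol
Product: 9 1-(2-bromoethyl)-4-(methoxymethoxy)benzene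
Conditions: MOMCl, i-Pr2NEt, CH2Cl2, 0 °C → rt
Reagents that add atoms: chloromethyl methyl ether (MOMCl), COCCl
Why: MOM ether formation under a hindered amine base, which is too weak to generate the free phenoxide that would displace the primary bromide by spirocyclisation.

Step 5
Reactants: 9 1-(2-bromoethyl)-4-(methoxymethoxy)benzene
Product: 10 {2-[4-(methoxymethoxy)phenyl]ethyl}magnesium bromide (THF solution, titrated and used directly)
Conditions: Mg turnings, I2 (cat.), THF, rt → 40 °C, slow addition
Reagents that add atoms: magnesium, [Mg]
Why: Grignard formation by insertion of magnesium into the primary C–Br bond, to which the aryl MOM ether is inert, with slow addition at moderate dilution to limit Wurtz coupling.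

Step 6
Reactants: 7 5-chloro-7-(methoxymethoxy)-2,2-dimethyl-8-(3-methylbut-2-en-1-yl)-2H-chromene; 10 {2-[4-(methoxymethoxy)phenyl]ethyl}magnesium bromide; 11 methyl chloroformate
Product: 15 methyl 7-(methoxymethoxy)-5-{2-[4-(methoxymethoxy)phenyl]ethyl}-2,2-dimethyl-8-(3-methylbut-2-en-1-yl)-2H-chromene-6-carboxylate, via C6 aryllithium 12 (not isolated), via C5–C6 aryne 13 (not isolated), via C6 arylmagnesium bromide 14 (not isolated)
Conditions: n-BuLi (1.05 equiv), THF, −78 °C; then 10 (2.5 equiv), −78 °C → rt; then 11 (excess), −78 °C → rt
Reagents that add atoms: none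
Why: n-BuLi removes the only hydrogen on the benzene ring, C6–H, which is acidified by the adjacent chlorine and reached through coordination to the C7 MOM ether (directed ortho-metalation), and on warming aryllithium 12 loses LiCl to give the C5–C6 aryne 13 in the presence of Grignard reagent 10. The closest known reaction type is the three-component coupling of 3-alkoxyarynes, generated by ortho-lithiation of 3-alkoxyhalobenzenes, with Grignard reagents followed by capture of the new arylmagnesium by a carbon electrophile. The σ-withdrawing C7 oxygen distorts and polarises the aryne so that the alkyl nucleophile adds to the distal C5 and the carbanion develops at C6 next to oxygen, where magnesium is also chelated by the MOM group; this site selectivity is the one the step needs, and the alkoxy group outweighs the weaker opposing bias of the C4a carbon substituent. Arylmagnesium 14 is then acylated by methyl chloroformate, and the resulting ester, flanked on both sides, should resist the excess Grignard reagent at low temperature. No ring is closed and no stereocentre is formed; the step makes the C5–CH2 and C6–CO2Me bonds and completes the hexasubstituted ring.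

Step 7
Reactants: 15 methyl 7-(methoxymethoxy)-5-{2-[4-(methoxymethoxy)phenyl]ethyl}-2,2-dimethyl-8-(3-methylbut-2-en-1-yl)-2H-chromene-6-carboxylate
Product: 17 methyl 7-hydroxy-5-[2-(4-hydroxyphenyl)ethyl]-2,2-dimethyl-8-(3-methylbut-2-en-1-yl)-2H-chromene-6-carboxylate, via C7 phenol mono-MOM ester 16 (not isolated)
Conditions: aq. HCl (3 M), MeOH, rt → 40 °C
Reagents that add atoms: none
Why: Acid-catalysed acetal methanolysis of both MOM ethers, in which the C7 ether ortho to the ester should cleave first, the methyl ester is unchanged in methanol, and the mild temperature is meant to keep the prenyl and chromene alkenes from being protonated into cyclisation onto the freed C7 hydroxyl, which is held in a hydrogen bond to the ester.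

**Compound list**

1 | 5-chlorobenzene-1,3-diol | Oc1cc(O)cc(Cl)c1 | starting material
2 | 3-methylbut-2-en-1-ol | CC(C)=CCO | starting material
3 | 5-chloro-2-(3-methylbut-2-en-1-yl)benzene-1,3-diol | CC(C)=CCc1c(O)cc(Cl)cc1O | intermediate
4 | 3-methylbut-2-enal | CC(C)=CC=O | starting material
5 | 3-chloro-5-hydroxy-6-(3-methylbut-2-en-1-yl)-2-(3-methylbut-2-en-1-ylidene)cyclohexa-3,5-dien-1-one (o-quinone methide, dienyl chain syn to the carbonyl) | O=C1/C(=C\C=C(C)C)C(Cl)=CC(O)=C1CC=C(C)C | intermediate (not isolated)
6 | 5-chloro-2,2-dimethyl-8-(3-methylbut-2-en-1-yl)-2H-chromen-7-ol | CC(C)=CCc1c(O)cc(Cl)c2C=CC(C)(C)Oc12 | intermediate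
7 | 5-chloro-7-(methoxymethoxy)-2,2-dimethyl-8-(3-methylbut-2-en-1-yl)-2H-chromene | COCOc1cc(Cl)c2C=CC(C)(C)Oc2c1CC=C(C)C | intermediate
8 | 4-(2-bromoethyl)phenol | Oc1ccc(CCBr)cc1 | starting material
9 | 1-(2-bromoethyl)-4-(methoxymethoxy)benzene | COCOc1ccc(CCBr)cc1 | intermediate
10 | {2-[4-(methoxymethoxy)phenyl]ethyl}magnesium bromide | COCOc1ccc(CC[Mg]Br)cc1 | intermediate
11 | methyl chloroformate | COC(=O)Cl | starting material
12 | [5-chloro-7-(methoxymethoxy)-2,2-dimethyl-8-(3-methylbut-2-en-1-yl)-2H-chromen-6-yl]lithium | [Li]c1c(OCOC)c(CC=C(C)C)c2OC(C)(C)C=Cc2c1Cl | intermediate (not isolated)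
13 | 7-(methoxymethoxy)-2,2-dimethyl-8-(3-methylbut-2-en-1-yl)-5,6-didehydro-2H-chromene (C5–C6 aryne) | COCOC1=C(CC=C(C)C)C2=C(C=CC(C)(C)O2)C#C1 | intermediate (not isolated)
14 | bromo{7-(methoxymethoxy)-5-{2-[4-(methoxymethoxy)phenyl]ethyl}-2,2-dimethyl-8-(3-methylbut-2-en-1-yl)-2H-chromen-6-yl}magnesium | Br[Mg]c1c(OCOC)c(CC=C(C)C)c2OC(C)(C)C=Cc2c1CCc1ccc(OCOC)cc1 | intermediate (not isolated)
15 | methyl 7-(methoxymethoxy)-5-{2-[4-(methoxymethoxy)phenyl]ethyl}-2,2-dimethyl-8-(3-methylbut-2-en-1-yl)-2H-chromene-6-carboxylate | COC(=O)c1c(OCOC)c(CC=C(C)C)c2OC(C)(C)C=Cc2c1CCc1ccc(OCOC)cc1 | intermediate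
16 | methyl 7-hydroxy-5-{2-[4-(methoxymethoxy)phenyl]ethyl}-2,2-dimethyl-8-(3-methylbut-2-en-1-yl)-2H-chromene-6-carboxylate | COC(=O)c1c(O)c(CC=C(C)C)c2OC(C)(C)C=Cc2c1CCc1ccc(OCOC)cc1 | intermediate (not isolated)
17 | methyl 7-hydroxy-5-[2-(4-hydroxyphenyl)ethyl]-2,2-dimethyl-8-(3-methylbut-2-en-1-yl)-2H-chromene-6-carboxylate | COC(=O)c1c(O)c(CC=C(C)C)c2c(c1CCc1ccc(O)cc1)C=CC(C)(C)O2 | target

**Step count**

Total steps: 7. Longest linear sequence: 5 (steps 1, 2, 3, 6, 7); the Grignard branch (steps 4, 5) joins at step 6.

**Steps most likely to fail**

Step 6. Three processes could divert the sequence. The aryne may be reduced by β-hydride transfer from the Grignard reagent instead of being carbometalated. Lithium may pass to magnesium before chloride is lost, so that aryne formation stalls. The prenyl CH2 may be metalated in competition with the ring. The fallback makes the same two bonds one at a time; it sets out from 7 (with 10 and 11) and comes back at 15. Chlorochromene 7 is lithiated as in step 6 to aryllithium 12, which is acylated at −78 °C, before LiCl can leave, with methyl chloroformate 11 to give methyl 5-chloro-7-(methoxymethoxy)-2,2-dimethyl-8-(3-methylbut-2-en-1-yl)-2H-chromene-6-carboxylate F1. Grignard reagent 10 is transmetalated with ZnCl2 to {2-[4-(methoxymethoxy)phenyl]ethyl}zinc chloride F2. Negishi coupling of F1 with F2 (Pd(OAc)2, SPhos, THF, 60 °C), helped by the ortho ester that activates the C5–Cl bond, should then form the C5–CH2 bond and give 15.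

Step 1. The allyl group may be delivered beside chlorine (C4) or to two ring positions, and the ortho-prenyl phenol may cyclise to a chroman on the acidic surface. The fallback fixes the site by halogenation; it sets out from 1 and comes back at 3. Iodination with I2 and NaHCO3 in water at 0 °C, conditions that place iodine between the hydroxyls of resorcinols, should give 5-chloro-2-iodobenzene-1,3-diol F3. Stille coupling of F3 with tributyl(3-methylbut-2-en-1-yl)stannane (Pd(PPh3)4, DMF, 90 °C), which transfers the allyl group mainly through its unsubstituted terminus and tolerates free phenols and the aryl chloride, should then give 3 without any acid treatment.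

Step 2. Condensation may be slow at a ring carbon that is flanked by chlorine and inductively deactivated, and pushing it with more aldehyde invites a second annulation at C6 of the first-formed chromenol. The fallback builds the pyran ring by sigmatropic rearrangement; it sets out from 3 and comes back at 6. One of the two equivalent hydroxyls of 3 is alkylated with 3-chloro-3-methylbut-1-yne (DBU, CuCl2·2H2O cat., MeCN, 0 °C) to 5-chloro-3-[(2-methylbut-3-yn-2-yl)oxy]-2-(3-methylbut-2-en-1-yl)phenol F4. Heating F4 in N,N-diethylaniline at 180 °C should bring about the aromatic propargyl Claisen rearrangement into the only free ortho position, giving 5-chloro-4-(3-methylbuta-1,2-dien-1-yl)-2-(3-methylbut-2-en-1-yl)benzene-1,3-diol F5. A 1,5-hydrogen shift in F5 leads to the o-quinone methide 5 of the main route, and oxa-6π electrocyclisation returns chromenol 6.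

**Further compounds**

F1 | step 6 | methyl 5-chloro-7-(methoxymethoxy)-2,2-dimethyl-8-(3-methylbut-2-en-1-yl)-2H-chromene-6-carboxylate | COC(=O)c1c(Cl)c2C=CC(C)(C)Oc2c(CC=C(C)C)c1OCOC
F2 | step 6 | {2-[4-(methoxymethoxy)phenyl]ethyl}zinc chloride | COCOc1ccc(CC[Zn]Cl)cc1
F3 | step 1 | 5-chloro-2-iodobenzene-1,3-diol | Oc1cc(Cl)cc(O)c1I
F4 | step 2 | 5-chloro-3-[(2-methylbut-3-yn-2-yl)oxy]-2-(3-methylbut-2-en-1-yl)phenol | C#CC(C)(C)Oc1cc(Cl)cc(O)c1CC=C(C)C
F5 | step 2 | 5-chloro-4-(3-methylbuta-1,2-dien-1-yl)-2-(3-methylbut-2-en-1-yl)benzene-1,3-diol | CC(C)=C=Cc1c(Cl)cc(O)c(CC=C(C)C)c1O
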